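Slowness is what I see first here: 0.26 mM of Z makes J one turnover at a time, while the J already made sits among Q that slowly takes it away as Q.J.

| setting | theta | alpha | delta | gamma |
|---|---|---|---|---|
| Q | 0.10 M | 0.20 M | 0.40 M | 0.80 M |
| L | 0.250 M (fed, over 15 min) | 0.250 M (fed, over 15 min) | 0.250 M (fed, over 15 min) | 0.250 M (fed, over 15 min) |
| Z | 0.26 mM | 0.26 mM | 0.26 mM | 0.26 mM |
| time | 20 min | 20 min | 20 min | 20 min |

    Q + J → Q.J (k1 = 0.015 /M/s)
    Q + L.Z ⇌ Q.L.Z (K2 = 47 /M, k2 = 16 /M/s)
    Q.L.Z → Z + J (k3 = 0.68 /s)
    L + Z ⇌ L.Z (K4 = 2.7 /M, k4 = 28 /M/s)

- a species is counted by the Q in it: one Q.J counts as two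
- "hardly changes" means that all values lie within two and a half points (for a concentration: within two and a half percent of the largest)
- run time (theta): 20 min

- [J] at the end for theta, alpha, delta, gamma, in this order
- how the row runs (rises, then falls / falls all the way / falls, then rises / rises all the way / hardly changes)

- I start with the main step alone, with every Z sitting as Q.L.Z: J is then made at 1.77 × 10⁻⁴ M/s, which over 20 min comes to 0.212 M, more than the 0.10 M of Q that theta holds, so this figure alone tells me little.
- Now I add Q + J → Q.J: in gamma a J lives about 83.3 s, shorter than the run, so there J stops piling up and stands where making and loss balance, and this gives my quantity, the standing level of J, which is the turnover of the catalyst divided by the rate constant of Q + J and by [Q], here with all the catalyst as Q.L.Z and [Q] at its charge, 0.0147 M.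
- At full turnover the level goes as one over [Q], so for delta it comes to 0.0295 M, twice that of gamma, and I expect the row to fall at its high end.
- In theta the same reckoning gives 0.118 M, more than the Q charged, and a J lives 11.1 min against a run of 20 min, so I expect the [J] of theta to lie under that figure; a top somewhere between is what I expect, though I cannot place it.
- Last comes the rest of the catalyst: a Q.L.Z lives 0.980 s, shorter than the run, so I take the forms of the catalyst as settled, each made as fast as it goes, which gives [Q.L.Z]/[L.Z] equal to [Q] over 0.0638 M.
- I do not take L + Z as an equilibrium, since in gamma L.Z falls back at 10.4 /s, slower than the 12.8 /s at which Q takes it; balancing the flow through L.Z instead gives [Z]/[L.Z] of 5.40 for [L] at half its charge.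
- In gamma, with [Q] still taken at its charge, that makes Q.L.Z the resting state, more of it standing than of Z, with 66.2% of the catalyst, and the level drops to 0.00973 M, the figure I commit to.
- The forecast gives 0.028 M, 0.029 M, 0.024 M and 0.013 M, a row that rises, then falls, and says “the row peaks weakly”.
- The simulation gives 0.0275 M, 0.0294 M, 0.0224 M and 0.0126 M, a row that rises, then falls and reads as turning near 0.17 M, with gamma higher than my figure and lower than the full-turnover level of 0.0147 M.
- In gamma at 20.0 min, with 62.1% of the catalyst as Q.L.Z and 71.8% of the Q left, the standing level comes to 0.0127 M, beside a [J] of 0.0126 M. In theta at that time, with 18.7% as Q.L.Z and 41.9% of the Q left, the level comes to 0.0525 M, higher than its [J] of 0.0275 M, and the half-life of J by Q + J there is 18 min.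

(Its constants come from no measurement; the run is a simulation.)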